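The numbers of this flask stand for no real mixture; what happens was integrated by code.

The substrate left faster for side product (5.73 × 10⁻⁴ min⁻¹) than for intermediate A (2.64 × 10⁻⁴ min⁻¹) at 20 °C, so I treated each flask as a race followed by a slow passage.

    intermediate A ⇌ intermediate B (K1 = 0.393, k1 = 1.69 × 10⁻⁵ min⁻¹, Ea1 = 101 kJ mol⁻¹, ΔH1 = −23.0 kJ mol⁻¹)
    substrate → side product (k2 = 5.73 × 10⁻⁴ min⁻¹, Ea2 = 105 kJ mol⁻¹)
    substrate → intermediate A (k3 = 2.64 × 10⁻⁴ min⁻¹, Ea3 = 97.0 kJ mol⁻¹)
    intermediate B → target (k4 = 6.45 × 10⁻⁴ min⁻¹, Ea4 = 96.0 kJ mol⁻¹)
    target ⇌ isomer of the product (K5 = 0.393, k5 = 0.00107 min⁻¹, Ea5 = 94.0 kJ mol⁻¹, ΔH5 = −43.0 kJ mol⁻¹)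
    (constants at 20 °C)

| flask | substrate | temperature | time | remark |
|---|---|---|---|---|
| delta | 0.50 M | 40 °C | 2.5 d |  |
| gamma | 0.50 M |  | 2.5 d | at 40 °C until 30 h, from then on at 20 °C |
| eta | 0.50 M | 20 °C | 2.5 d |  |

1. the best flask by amount of target, in percent of the substrate charged; "all alike" if 1.5 percentage points covers them all (delta / gamma / eta / all alike)
2. amount of target at the end, in percent of the substrate charged, delta
3. amount of target at the end, in percent of the substrate charged, gamma
4. amount of target at the end, in percent of the substrate charged, eta

I built delta up one process at a time, carrying each constant to 40 °C with its activation energy or enthalpy. The passage from intermediate A to intermediate B, at 2.38 × 10⁻⁴ min⁻¹, was slower than the step from intermediate B to target, at 0.00798 min⁻¹, so I took it as the rate-limiting step, and with that passage as the sole process target reached 57.6% of the charge.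

Next I added the race: at 40 °C the substrate went to side product at 0.00898 min⁻¹ and to intermediate A at 0.00335 min⁻¹, so it lasted 81.1 min on average, far less than the run, and the selectivity φ, the share entering intermediate A, was 27.2%, which cut the figure to 15.7%.

Then I let intermediate B fall back: the ratio of falling back to going on was 0.139, which gave 2.09 × 10⁻⁴ min⁻¹ for the drain constant κ, the forward constant of the passage divided by one plus that ratio, and the figure fell to 14.4%.

Last came the isomer, with constant 0.127 at 40 °C, which left 12.8% as target for delta.

For gamma I stopped the drain at 30 h, since the cold constant 1.58 × 10⁻⁵ min⁻¹ was smaller, and I re-divided by the cold isomer balance, which relaxes with a half-life of 3.05 h, short against the remaining time; that gave 6.13%.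

For eta the substrate lifetime was a third of the run, so the same formula gave me a ceiling, 1.26%. My ranking put delta first.

The forecast also named delta, with 12.2% for delta, 6% for gamma and 0.52% for eta, a lower delta than mine and a point value for eta where I held a ceiling, and it expected that on cooling “the fast exothermic target–isomer equilibrium shifts towards isomer”.

The simulation gave 12.3% for delta, 5.99% for gamma and 0.507% for eta, so delta led.

Delta ended with intermediate A at 13.0%, and φ with the drain gives 12.8%. A flask like delta kept at 15 °C has κ of 7.81 × 10⁻⁶ min⁻¹, smaller than the 2.09 × 10⁻⁴ min⁻¹ of delta, and φ of 32.8%, and the same reckoning gives 0.592% of target, a ceiling above the 0.112% that flask held, with 23.4% of substrate still present. Its intermediate A, reckoned as φ times the substrate consumed, less the drain, comes to 24.4%, and the flask held 24.7%.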